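## Analysis of the target

The target, 2-(2,6-dimethoxy-4-propylphenoxy)-4-(3-hydroxypropyl)-6-methoxyphenol (11), is a diaryl ether of two C6–C3 units. It has two benzene rings joined by one oxygen, no further ring and no stereocentre. Ring A is a 2,6-dimethoxy-4-propylphenyl group bound through its C1 oxygen, so the bridging oxygen sits between two methoxy groups. Ring B carries three neighbouring oxygens that are all different: the aryloxy group at C1, a free hydroxyl at C2 and a methoxy group at C3. It also carries a 3-hydroxypropyl chain at C5, para to the free hydroxyl. The sensitive parts are the electron-rich free phenol, which is easily oxidised, and the primary alcohol, which must be masked whenever a strong base is used. The difficulty lies in the crowded ether bridge, which has three ortho oxygen substituents around it, and in telling the three oxygens of ring B apart without a chain of protecting-group steps. The strategy rests on C2 of ring B. In the compound that lacks the C2 hydroxyl, this carbon bears the only aromatic hydrogen lying between two oxygen-bearing carbons (C1–OAr and C3–OMe), so it is the most acidic aryl C–H and can be turned into C–OH last.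

## Retrosynthetic reasoning

11 ⇒ 10. The O–Si bond of the primary alcohol is cut first. The alcohol has to be masked during the organolithium step, and a triisopropylsilyl ether withstands alkyllithium base, phosphate in hot DMSO and buffered peroxide. The forward step only has to remove silicon without exposing the free phenol to basic, oxidising conditions.

10 ⇒ 7. The C2–O bond of ring B is cut. Of the three oxygens on ring B, only this one sits on a carbon whose C–H is activated by two flanking oxygen substituents in the deoxy compound. Removing it turns ring B into a 1,3,5-trisubstituted arene with no substituent next to the ether oxygen, which eases the ether synthesis one step earlier. It also removes the need to differentiate three adjacent oxygens by protecting groups, because C–H acidity dictates the position of the hydroxyl. The forward reaction must metalate C2 in preference to four other aryl C–H bonds and two benzylic methylenes, then convert C–Li into C–O through the aryllithium 8 and the borate 9.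

7 ⇒ 5 + 6. The bond between C1 of ring B and the bridging oxygen is cut, not the bond on the ring A side. The ring A side would require a di-ortho-substituted, electron-rich aryl halide as electrophile. Cutting on the ring B side gives a bromide with two free ortho positions (5) and a phenol that already holds every substituent of ring A and can be bought (6). The forward reaction is a copper-catalysed O-arylation that must tolerate the two ortho methoxy groups of the phenoxide. Assembling ring B from a non-aromatic six-membered precursor and aromatising it later would avoid the coupling, but it costs several redox and carbon–carbon bond-forming steps. The direct arylation keeps 7 three steps from purchased materials.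

5 ⇒ 4. The O–Si bond is cut; the forward step is a routine silylation. The silyl group is put on before the coupling so that the primary alcohol cannot compete as a nucleophile at copper.

4 ⇒ 1 + 2. The bond between the ring B carbon and the first CH2 of the side chain is cut. Dibromide 1 is symmetrical, so a single bromine–lithium exchange desymmetrises it through aryllithium 3. Opening of the four-membered cyclic ether 2 by 3 supplies all three chain carbons and the terminal hydroxyl in one operation. The bromine that remains is the handle for the ether synthesis.

## Alternatives that were turned down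

Alternative 1: Ring A is taken apart at two C–C bonds, C4–C5 and C1–C6. In the forward direction NaOMe promotes conjugate addition of dimethyl malonate A3 to the aryloxymethyl enone A2, and the aryloxy-bearing methylene then closes onto a malonate ester in a Claisen condensation. This gives the cyclohexanedione ester A1, in which the future ring A already carries the ether oxygen between two carbonyls and the propyl group opposite. In its favour, the crowded C–O bond would be made earlier by plain alkylation of a phenol with a halomethyl ketone. That is more dependable than any aryl coupling, and on this point it is stronger than the chosen route. Against it, ring A arrives two oxidation levels away from an arene. A1 must be decarboxylated, dehydrogenated, and methylated on both hydroxyls next to the aryloxy group. The ring B partner must come with its three oxygens already differentiated (benzyl, methyl, free) and with the chain as an ester, so reduction and hydrogenolysis are also needed at the end. The aryloxy-bearing carbon of A1 lies between two carbonyls and is open to retro-Claisen cleavage by methoxide. The sequence is roughly twice as long as the chosen one. The chosen strategy instead buys ring A complete and needs no redox adjustment of either ring.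

Alternative 2: The bridging C–O bond is cut on the ring A side at the dione oxidation level. Rh2(OAc)4 would decompose the diazo dione A5, and the resulting carbene would insert into the single free O–H of the ring B phenol A6 to give the 2-aryloxy-1,3-dione A4. O–H insertion is convergent, neutral and little affected by steric crowding, so it is as strong as or stronger than a copper coupling for this bond. Against it, the acceptor-substituted rhodium carbene is strongly electrophilic and A6 is an electron-rich arene, so attack on the ring or at ring C–H bonds competes with O–H insertion. A4 still needs aromatisation, double O-methylation, ester reduction and debenzylation. A6 itself requires two adjacent hydroxyls of an earlier ring B building block to be told apart, which is the target's own selectivity problem moved upstream. The chosen route is shorter and lets C–H acidity, not protecting-group selectivity, place the free hydroxyl.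

Alternative 3: The bond between C5 of ring B and the side chain is cut. Heating the allyl ether A8 would trigger two successive [3,3] shifts, first to a blocked ortho dienone and then on to the para carbon, giving the allylphenol A7. Anti-Markovnikov hydration of the alkene would then lead to 11. The regiochemistry is fixed by structure because both ortho positions are blocked, no organometallic selectivity is involved, and the free phenol appears at the right carbon in the same step. On regiocontrol this is stronger than the chosen key step. Against it, the rearrangement solves the easy bond. A8 already contains the diaryl ether with an oxygen substituent ortho to the bridge on ring B, which is the most hindered version of the coupling, and it again needs two neighbouring ring B oxygens to be differentiated beforehand. The blocked dienone intermediates can also divert at the temperature required, and a hydroboration step remains. The chosen strategy addresses the hard bonds directly: it makes the ether on an unhindered ring B and adds the third oxygen afterwards.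

Key step: step 4

Remark on the chemistry: 1, 2 and 6 are taken as purchased materials; 11 has no stereocentre, so no stereochemical assumption is needed.

## Route

Step 1
Reactants: 1 1,3-dibromo-5-methoxybenzene; 2 oxetane
Product: 4 3-(3-bromo-5-methoxyphenyl)propan-1-ol, via (3-bromo-5-methoxyphenyl)lithium 3 (not isolated)
Conditions: n-BuLi (1.0 equiv), Et2O, −78 °C; then 2, BF3·OEt2, THF, −78 °C; aq. NH4Cl
Reagents that add atoms: none
Why: Bromine–lithium exchange on the symmetrical dibromide stops after one exchange because aryllithium 3 resists a second exchange; 3 then opens BF3-activated oxetane by SN2 attack at a ring CH2 (Lewis-acid-promoted oxetane opening by an organolithium), which delivers the three-carbon chain and the primary alcohol in one operation and leaves the second bromide for step 3.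

Step 2
Reactants: 4 3-(3-bromo-5-methoxyphenyl)propan-1-ol
Product: 5 [3-(3-bromo-5-methoxyphenyl)propoxy]tri(propan-2-yl)silane
Conditions: TIPSCl, imidazole, DMF, rt
Reagents that add atoms: chlorotri(propan-2-yl)silane (TIPSCl), CC(C)[Si](Cl)(C(C)C)C(C)C
Why: Imidazole-assisted silylation of a primary alcohol; the triisopropylsilyl ether is chosen because it should withstand phosphate base in hot DMSO, n-BuLi/TMEDA and buffered peroxide.

Step 3
Reactants: 5 [3-(3-bromo-5-methoxyphenyl)propoxy]tri(propan-2-yl)silane; 6 2,6-dimethoxy-4-propylphenol
Product: 7 {3-[3-(2,6-dimethoxy-4-propylphenoxy)-5-methoxyphenyl]propoxy}tri(propan-2-yl)silane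
Conditions: CuI (10 mol%), picolinic acid (20 mol%), K3PO4, degassed DMSO, 90 °C, Ar
Reagents that add atoms: none
Why: Ligand-accelerated Ullmann diaryl ether synthesis: the picolinate-bound copper phenoxide of 6 reacts with the aryl bromide, whose two free ortho positions keep all the steric load on the phenol side; electron-rich di-ortho-substituted phenols are competent nucleophiles under these conditions, and the silyl and methyl ethers are stable to K3PO4 in DMSO.

Step 4
Reactants: 7 {3-[3-(2,6-dimethoxy-4-propylphenoxy)-5-methoxyphenyl]propoxy}tri(propan-2-yl)silane
Product: 10 2-(2,6-dimethoxy-4-propylphenoxy)-6-methoxy-4-{3-[tri(propan-2-yl)silyloxy]propyl}phenol, via C2-lithiated diaryl ether 8 (not isolated), via lithium aryl(trimethoxy)borate 9 (not isolated)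
Conditions: n-BuLi, TMEDA, Et2O, 0 °C → rt; B(OMe)3, −78 °C → rt; AcOH, 30% aq. H2O2, 0 °C → rt; aq. Na2S2O3
Reagents that add atoms: hydrogen peroxide, OO
Why: Directed ortho-metalation followed by borylation and oxidation, the aryllithium–borate–peroxide route to phenols. n-BuLi·TMEDA binds to the methoxy oxygen at C3 and the diaryl ether oxygen at C1 of ring B and removes the C2 proton, the only aromatic hydrogen flanked by two oxygen-bearing carbons and therefore the most acidic one, to give 8. 8 adds to B(OMe)3 to form the ate complex 9; hydroperoxide then replaces methoxide on boron, the aryl group migrates from boron to oxygen at the same carbon, and hydrolysis of the borate ester releases phenol 10. The closest known reaction type is the C2 lithiation of resorcinol dialkyl ethers and 3-aryloxyanisoles with hydroxylation through the borate. No ring is closed and no stereocentre is formed. The step needs site selectivity among five aryl C–H bonds and two benzylic methylenes: C4 and C6 of ring B and C3/C5 of ring A each have one oxygen neighbour and an alkyl group on the other side, so they are less acidic and less well chelated. The triisopropylsilyl ether and the methyl ethers are inert to the base at 0 °C, and the acetic acid buffer keeps 10 protonated so that the electron-rich phenol is not oxidised further.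

Step 5
Reactants: 10 2-(2,6-dimethoxy-4-propylphenoxy)-6-methoxy-4-{3-[tri(propan-2-yl)silyloxy]propyl}phenol
Product: 11 2-(2,6-dimethoxy-4-propylphenoxy)-4-(3-hydroxypropyl)-6-methoxyphenol
Conditions: TBAF, AcOH, THF, rt
Reagents that add atoms: none
Why: Fluoride-induced cleavage of a silyl ether, driven by Si–F bond formation; acetic acid buffers the medium so that the air-sensitive phenoxide of 11 is not generated, and no other group should react.

## Compound list

1 | 1,3-dibromo-5-methoxybenzene (3,5-dibromoanisole) | COc1cc(Br)cc(Br)c1 | starting material
2 | oxetane | C1COC1 | starting material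
3 | (3-bromo-5-methoxyphenyl)lithium (formed in the flask) | [Li]c1cc(Br)cc(OC)c1 | intermediate
4 | 3-(3-bromo-5-methoxyphenyl)propan-1-ol | COc1cc(Br)cc(CCCO)c1 | intermediate
5 | [3-(3-bromo-5-methoxyphenyl)propoxy]tri(propan-2-yl)silane | COc1cc(Br)cc(CCCO[Si](C(C)C)(C(C)C)C(C)C)c1 | intermediate
6 | 2,6-dimethoxy-4-propylphenol | CCCc1cc(OC)c(O)c(OC)c1 | starting material
7 | {3-[3-(2,6-dimethoxy-4-propylphenoxy)-5-methoxyphenyl]propoxy}tri(propan-2-yl)silane | CCCc1cc(OC)c(Oc2cc(CCCO[Si](C(C)C)(C(C)C)C(C)C)cc(OC)c2)c(OC)c1 | intermediate
8 | {2-(2,6-dimethoxy-4-propylphenoxy)-6-methoxy-4-[3-(tri(propan-2-yl)silyloxy)propyl]phenyl}lithium (formed in the flask) | CCCc1cc(OC)c(Oc2cc(CCCO[Si](C(C)C)(C(C)C)C(C)C)cc(OC)c2[Li])c(OC)c1 | intermediate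
9 | lithium {2-(2,6-dimethoxy-4-propylphenoxy)-6-methoxy-4-[3-(tri(propan-2-yl)silyloxy)propyl]phenyl}trimethoxyborate (formed in the flask) | [Li+].CCCc1cc(OC)c(Oc2cc(CCCO[Si](C(C)C)(C(C)C)C(C)C)cc(OC)c2[B-](OC)(OC)OC)c(OC)c1 | intermediate
10 | 2-(2,6-dimethoxy-4-propylphenoxy)-6-methoxy-4-{3-[tri(propan-2-yl)silyloxy]propyl}phenol | CCCc1cc(OC)c(Oc2cc(CCCO[Si](C(C)C)(C(C)C)C(C)C)cc(OC)c2O)c(OC)c1 | intermediate
11 | 2-(2,6-dimethoxy-4-propylphenoxy)-4-(3-hydroxypropyl)-6-methoxyphenol | CCCc1cc(OC)c(Oc2cc(CCCO)cc(OC)c2O)c(OC)c1 | target

## Step count and least certain steps

Total step count: 5. Longest linear sequence: 5 steps (1 → 4 → 5 → 7 → 10 → 11); 6 is purchased and enters at step 3.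

Step 4 (key step). The most likely failures are:
- metalation at the wrong site: at C6 of ring B, where a ring A methoxy group can help hold lithium, or ortho to a ring A methoxy group;
- incomplete metalation, because the crowded diaryl ether oxygen coordinates lithium poorly;
- further oxidation of the electron-rich phenol during the peroxide treatment.

The fallback sets out from 6 and rejoins the route at 11. It places the C2 oxygen by a carbonyl-to-oxygen exchange and involves no metalation. 6 is heated with purchased 4-bromo-2-fluoro-6-methoxybenzaldehyde (COc1cc(Br)cc(F)c1C=O; K2CO3, DMF, 90 °C). The ortho formyl group activates the fluoride for displacement and gives 4-bromo-2-(2,6-dimethoxy-4-propylphenoxy)-6-methoxybenzaldehyde F1. Sonogashira coupling of F1 with prop-2-yn-1-ol (Pd(PPh3)2Cl2, CuI, Et3N, 60 °C), helped by the para formyl group, gives 2-(2,6-dimethoxy-4-propylphenoxy)-4-(3-hydroxyprop-1-yn-1-yl)-6-methoxybenzaldehyde F2. Baeyer–Villiger (Dakin-type) oxidation with mCPBA in CH2Cl2 turns the formyl carbon into 2-(2,6-dimethoxy-4-propylphenoxy)-4-(3-hydroxyprop-1-yn-1-yl)-6-methoxyphenyl formate F3. K2CO3 in MeOH cleaves F3 to 2-(2,6-dimethoxy-4-propylphenoxy)-4-(3-hydroxyprop-1-yn-1-yl)-6-methoxyphenol F4. Hydrogenation (H2, Pd/C, EtOAc) then saturates the alkyne and gives 11 directly.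

Step 3. The coupling may be slow or stall because the two ortho methoxy groups crowd the copper phenoxide. Protodebromination of 5 and oxidative degradation of the phenoxide by traces of oxygen at 90 °C may then take over. The fallback sets out from 5 and rejoins the route at 7. Bromine–lithium exchange on 5 (n-BuLi, THF, −78 °C), trapping with B(OiPr)3 and mild aqueous acid should give {3-methoxy-5-[3-(tri(propan-2-yl)silyloxy)propyl]phenyl}boronic acid F5. Chan–Lam coupling of F5 with 6 (Cu(OAc)2, pyridine, 4 Å molecular sieves, CH2Cl2, dry air, rt) forms the same C–O bond at room temperature by a different mechanism, transmetalation from boron to divalent copper and reductive elimination from trivalent copper, and gives 7.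

Step 1. Transfer of the aryl group from lithium to boron, or BF3-induced oligomerisation of oxetane, may outrun the ring opening, and the aryllithium may be butylated by the 1-bromobutane formed in the exchange. The fallback sets out from 1 and rejoins the route at 4. The same mono-exchange gives 3, which is allylated (allyl bromide, catalytic CuBr·SMe2, −78 °C → rt) to 1-bromo-3-methoxy-5-(prop-2-en-1-yl)benzene F6. Anti-Markovnikov hydroboration–oxidation of F6 (9-BBN, THF; NaOH, H2O2) gives 4.

Further compounds

F1 | step 4 | 4-bromo-2-(2,6-dimethoxy-4-propylphenoxy)-6-methoxybenzaldehyde | CCCc1cc(OC)c(Oc2cc(Br)cc(OC)c2C=O)c(OC)c1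
F2 | step 4 | 2-(2,6-dimethoxy-4-propylphenoxy)-4-(3-hydroxyprop-1-yn-1-yl)-6-methoxybenzaldehyde | CCCc1cc(OC)c(Oc2cc(C#CCO)cc(OC)c2C=O)c(OC)c1
F3 | step 4 | 2-(2,6-dimethoxy-4-propylphenoxy)-4-(3-hydroxyprop-1-yn-1-yl)-6-methoxyphenyl formate | CCCc1cc(OC)c(Oc2cc(C#CCO)cc(OC)c2OC=O)c(OC)c1
F4 | step 4 | 2-(2,6-dimethoxy-4-propylphenoxy)-4-(3-hydroxyprop-1-yn-1-yl)-6-methoxyphenol | CCCc1cc(OC)c(Oc2cc(C#CCO)cc(OC)c2O)c(OC)c1
F5 | step 3 | {3-methoxy-5-[3-(tri(propan-2-yl)silyloxy)propyl]phenyl}boronic acid | COc1cc(CCCO[Si](C(C)C)(C(C)C)C(C)C)cc(B(O)O)c1
F6 | step 1 | 1-bromo-3-methoxy-5-(prop-2-en-1-yl)benzene | C=CCc1cc(Br)cc(OC)c1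
A1 | alternative 1 | methyl 3-[2-(benzyloxy)-3-methoxy-5-(3-methoxy-3-oxopropyl)phenoxy]-2,4-dioxo-6-propylcyclohexane-1-carboxylate | CCCC1CC(=O)C(Oc2cc(CCC(=O)OC)cc(OC)c2OCc2ccccc2)C(=O)C1C(=O)OC
A2 | alternative 1 | methyl 3-[4-(benzyloxy)-3-methoxy-5-{[(3E)-2-oxohept-3-en-1-yl]oxy}phenyl]propanoate | CCC/C=C/C(=O)COc1cc(CCC(=O)OC)cc(OC)c1OCc1ccccc1
A3 | alternative 1 | dimethyl malonate | COC(=O)CC(=O)OC
A4 | alternative 2 | methyl 3-{4-(benzyloxy)-3-[(2,6-dioxo-4-propylcyclohexyl)oxy]-5-methoxyphenyl}propanoate | CCCC1CC(=O)C(Oc2cc(CCC(=O)OC)cc(OC)c2OCc2ccccc2)C(=O)C1
A5 | alternative 2 | 2-diazo-5-propylcyclohexane-1,3-dione | CCCC1CC(=O)C(=[N+]=[N-])C(=O)C1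
A6 | alternative 2 | methyl 3-[4-(benzyloxy)-3-hydroxy-5-methoxyphenyl]propanoate | COC(=O)CCc1cc(O)c(OCc2ccccc2)c(OC)c1
A7 | alternative 3 | 4-allyl-2-(2,6-dimethoxy-4-propylphenoxy)-6-methoxyphenol | C=CCc1cc(OC)c(O)c(Oc2c(OC)cc(CCC)cc2OC)c1
A8 | alternative 3 | 2-[2-(allyloxy)-3-methoxyphenoxy]-1,3-dimethoxy-5-propylbenzene | C=CCOc1c(OC)cccc1Oc1c(OC)cc(CCC)cc1OC
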